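The tetramer is cut at its three C4–C8 interflavan bonds into one benzyl-protected (2R,3R)-flavan-3-ol, which serves all four units, and ring C of that unit is cut across O1–C8a and C3–C4. The key step exploits the 1,3-relationship of the aryl carbon C8a and the benzylic carbon C4 on ring A: an ortho-fluorobenzylic chloride meets the O,C-dilithiated form of an (R)-α-hydroxybenzyl-1,3-dithiane, whose carbanion (C3 as a masked ketone) is benzylated and whose alkoxide (O1) then displaces fluoride, so that ring C closes in one flask with C2 already set. Unmasking, cis-selective reduction, C4 oxidation and three C4-cation couplings build the chain.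

Key step: step 7

Remark: since one monomer supplies every flavan unit, step 7 closes ring C of the uppermost unit as well as of the other three; compounds 2 and 6 are taken as purchasable.

Step 1
Reactants: 1 1,3-dithiane; 2 methyl 3,4-bis(benzyloxy)benzoate
Product: 4 [3,4-bis(benzyloxy)phenyl](1,3-dithian-2-yl)methanone, via 2-lithio-1,3-dithiane 3 (not isolated)
Conditions: 1 (2.1 equiv), n-BuLi (2.1 equiv), THF, −30 °C; then 2, −78 → 0 °C; H2O
Reagents that add atoms: none
Why: Corey–Seebach acyl substitution of the ester by the dithianyl anion, in which the acidic 2-acyl-1,3-dithiane is deprotonated by the second equivalent of 3 as it forms, which should prevent a second addition; no stereocenter arises.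

Step 2
Reactants: 4 [3,4-bis(benzyloxy)phenyl](1,3-dithian-2-yl)methanone
Product: 5 (R)-[3,4-bis(benzyloxy)phenyl](1,3-dithian-2-yl)methanol
Conditions: RuCl[(S,S)-TsDPEN](p-cymene) (1 mol %), HCO2H/Et3N (5:2), CH2Cl2, 30 °C
Reagents that add atoms: none
Why: Noyori–Ikariya asymmetric transfer hydrogenation of an aryl ketone, in which the CH–π contact between the aryl group and the arene ligand of the (S,S)-catalyst fixes the face of hydride delivery, should set the carbinol carbon (the later C2) as R, the dithianyl group outranking the aryl group.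

Step 3
Reactants: 6 5-fluorobenzene-1,3-diol
Product: 7 1,3-bis(benzyloxy)-5-fluorobenzene
Conditions: BnBr (2.2 equiv), K2CO3, DMF, 60 °C
Reagents that add atoms: benzyl bromide, BrCc1ccccc1
Why: Williamson etherification of both phenols; no stereocenter is involved.

Step 4
Reactants: 7 1,3-bis(benzyloxy)-5-fluorobenzene
Product: 8 2,4-bis(benzyloxy)-6-fluorobenzaldehyde
Conditions: POCl3 (1.5 equiv), DMF, 0 → 70 °C; then ice-water
Reagents that add atoms: N,N-dimethylformamide, CN(C)C=O; water, O
Why: Vilsmeier–Haack formylation should take place para to one benzyloxy group and ortho to the other, next to fluorine, rather than at the more crowded carbon between the two ethers; no stereocenter is involved.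

Step 5
Reactants: 8 2,4-bis(benzyloxy)-6-fluorobenzaldehyde
Product: 9 [2,4-bis(benzyloxy)-6-fluorophenyl]methanol
Conditions: NaBH4, THF/MeOH, 0 °C
Reagents that add atoms: none
Why: Borohydride reduction of the aryl aldehyde to the benzylic alcohol; no stereocenter is involved.

Step 6
Reactants: 9 [2,4-bis(benzyloxy)-6-fluorophenyl]methanol
Product: 10 1,5-bis(benzyloxy)-2-(chloromethyl)-3-fluorobenzene
Conditions: SOCl2, pyridine, Et2O, 0 °C; used crude
Reagents that add atoms: thionyl chloride, O=S(Cl)Cl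
Why: Chlorodehydroxylation of the electron-rich benzylic alcohol through its chlorosulfite in the presence of pyridine, the easily ionised 2,4-dialkoxybenzyl chloride being carried on without purification.

Step 7
Reactants: 5 (R)-[3,4-bis(benzyloxy)phenyl](1,3-dithian-2-yl)methanol; 10 1,5-bis(benzyloxy)-2-(chloromethyl)-3-fluorobenzene
Product: 13 (2R)-5,7-bis(benzyloxy)-2-[3,4-bis(benzyloxy)phenyl]spiro[chromane-3,2'-[1,3]dithiane], via dilithiated dithianyl carbinol 11 (not isolated), via C-benzylated lithium alkoxide 12 (not isolated)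
Conditions: n-BuLi (2.1 equiv), THF, −30 °C; 10 (1.0 equiv), −78 → 0 °C; then t-BuOK (1.2 equiv), DMPU, 65 °C
Reagents that add atoms: none
Why: n-BuLi removes the O–H and then the dithiane C–H of 5, and the soft carbanion of 11 (the later C3) displaces chloride from the benzylic carbon of 10 (the later C4) in an SN2 step, forming C3–C4 and leaving alkoxide 12. After lithium–potassium exchange with t-BuOK in THF–DMPU, the alkoxide oxygen (O1) adds to the fluorine-bearing carbon of ring A (C8a), to which both benzyloxy groups stand meta so that they do not feed electron density onto it, and fluoride leaves from the Meisenheimer adduct, forming O1–C8a. The closest known reaction types are the Corey–Seebach alkylation of a 2-substituted 2-lithio-1,3-dithiane by a benzyl halide and the intramolecular SNAr etherification of a fluoroarene by a tethered secondary alkoxide. Ring C closes as a six-membered ring in the 6-exo sense, fluoride leaving outside the new ring, helped by the geminal disubstitution at C3. No stereocenter is created, since C3 is a spiro dithioketal carbon, and C2 keeps the R configuration because neither its C–H nor its C–O bond is touched. The step needs C- before O-benzylation, which the much more nucleophilic carbanion, one equivalent of 10 and −78 °C should secure, and closure through O1 alone, which holds because no other free heteroatom nucleophile is present and fluorine marks the only arene carbon that O1 can reach.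

Step 8
Reactants: 13 (2R)-5,7-bis(benzyloxy)-2-[3,4-bis(benzyloxy)phenyl]spiro[chromane-3,2'-[1,3]dithiane]
Product: 14 (2R)-5,7-bis(benzyloxy)-2-[3,4-bis(benzyloxy)phenyl]chroman-3-one
Conditions: MeI (excess), CaCO3, MeCN/H2O (9:1), 45 °C
Reagents that add atoms: water, O
Why: Alkylative dithioketal hydrolysis (S-methylation, ring opening to a thionium ion, capture by water) under carbonate buffering should release the C3 ketone without enolising the benzylic C2 stereocenter next to it.

Step 9
Reactants: 14 (2R)-5,7-bis(benzyloxy)-2-[3,4-bis(benzyloxy)phenyl]chroman-3-one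
Product: 15 (2R,3R)-5,7-bis(benzyloxy)-2-[3,4-bis(benzyloxy)phenyl]chroman-3-ol (5,7,3',4'-tetra-O-benzyl-(−)-epicatechin)
Conditions: Li[HB(sec-Bu)3], LiBr, THF, −78 °C
Reagents that add atoms: none
Why: Reduction of the chroman-3-one by a bulky trialkylborohydride should deliver hydride to the ring face opposite the C2 aryl group, so that C2 controls the new C3 stereocenter and the 2,3-cis (3R) alcohol results.

Step 10
Reactants: 15 5,7,3',4'-tetra-O-benzyl-(−)-epicatechin
Product: 16 4β-(2-ethoxyethoxy)-5,7,3',4'-tetra-O-benzyl-(−)-epicatechin (2R,3R; ether at C4 trans to the C3 hydroxyl group)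
Conditions: DDQ (2 equiv), 2-ethoxyethanol (5 equiv), CH2Cl2, rt
Reagents that add atoms: 2-ethoxyethanol, CCOCCO
Why: Benzylic oxidation by DDQ, which abstracts hydride from C4 to give a cation stabilised by ring A that 2-ethoxyethanol should trap anti to the C3 hydroxyl group (4β ether, 3,4-trans).

Step 11
Reactants: 16 4β-(2-ethoxyethoxy)-5,7,3',4'-tetra-O-benzyl-(−)-epicatechin; 15 5,7,3',4'-tetra-O-benzyl-(−)-epicatechin
Product: 17 octa-O-benzyl epicatechin-(4β→8)-epicatechin (both units 2R,3R; interflavan bond trans to the C3 hydroxyl group)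
Conditions: 15 (4 equiv), TMSOTf (0.5 equiv), CH2Cl2, −78 °C
Reagents that add atoms: none
Why: Lewis acid-promoted flavan-4-yl cation coupling (a Friedel–Crafts alkylation), in which TMSOTf ionises the C4 ether of 16 and C8 of ring A of 15 attacks the cation anti to the C3 hydroxyl group, which should set C4 as 4β (3,4-trans), while the excess of 15 limits further chain growth.

Step 12
Reactants: 16 4β-(2-ethoxyethoxy)-5,7,3',4'-tetra-O-benzyl-(−)-epicatechin; 17 octa-O-benzyl epicatechin-(4β→8)-epicatechin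
Product: 18 dodeca-O-benzyl epicatechin-(4β→8)-epicatechin-(4β→8)-epicatechin
Conditions: 17 (3 equiv), TMSOTf (0.5 equiv), CH2Cl2, −78 °C
Reagents that add atoms: none
Why: The same cation coupling, in which the free C8 of the upper unit of 17, the least hindered doubly activated arene position, should attack the C4 cation anti to its C3 hydroxyl group (4β, 3,4-trans).

Step 13
Reactants: 16 4β-(2-ethoxyethoxy)-5,7,3',4'-tetra-O-benzyl-(−)-epicatechin; 18 dodeca-O-benzyl epicatechin-(4β→8)-epicatechin-(4β→8)-epicatechin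
Product: 19 hexadeca-O-benzyl epicatechin-(4β→8)-epicatechin-(4β→8)-epicatechin-(4β→8)-epicatechin
Conditions: 18 (2.5 equiv), TMSOTf (0.5 equiv), CH2Cl2, −78 °C
Reagents that add atoms: none
Why: The same cation coupling with C8 of the uppermost unit of 18 as the nucleophile, the new C4 stereocenter again being set 3,4-trans (4β) by approach anti to the C3 hydroxyl group of the cation.

Step 14
Reactants: 19 hexadeca-O-benzyl epicatechin-(4β→8)-epicatechin-(4β→8)-epicatechin-(4β→8)-epicatechin
Product: 20 epicatechin-(4β→8)-epicatechin-(4β→8)-epicatechin-(4β→8)-epicatechin (the target tetramer)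
Conditions: H2 (1 atm), Pd(OH)2/C, THF/MeOH/H2O, rt
Reagents that add atoms: none
Why: Hydrogenolysis of the sixteen benzyl ethers over Pd(OH)2/C under neutral conditions should leave the acid-sensitive interflavan bonds and all eleven stereocenters untouched.

Compound list
1 | 1,3-dithiane | C1CSCSC1 | starting material
2 | methyl 3,4-bis(benzyloxy)benzoate | COC(=O)c1ccc(OCc2ccccc2)c(OCc2ccccc2)c1 | starting material
3 | 2-lithio-1,3-dithiane | [Li]C1SCCCS1 | intermediate
4 | [3,4-bis(benzyloxy)phenyl](1,3-dithian-2-yl)methanone | O=C(c1ccc(OCc2ccccc2)c(OCc2ccccc2)c1)C1SCCCS1 | intermediate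
5 | (R)-[3,4-bis(benzyloxy)phenyl](1,3-dithian-2-yl)methanol | O[C@H](c1ccc(OCc2ccccc2)c(OCc2ccccc2)c1)C1SCCCS1 | intermediate
6 | 5-fluorobenzene-1,3-diol | Oc1cc(O)cc(F)c1 | starting material
7 | 1,3-bis(benzyloxy)-5-fluorobenzene | Fc1cc(OCc2ccccc2)cc(OCc2ccccc2)c1 | intermediate
8 | 2,4-bis(benzyloxy)-6-fluorobenzaldehyde | O=Cc1c(F)cc(OCc2ccccc2)cc1OCc1ccccc1 | intermediate
9 | [2,4-bis(benzyloxy)-6-fluorophenyl]methanol | OCc1c(F)cc(OCc2ccccc2)cc1OCc1ccccc1 | intermediate
10 | 1,5-bis(benzyloxy)-2-(chloromethyl)-3-fluorobenzene | ClCc1c(F)cc(OCc2ccccc2)cc1OCc1ccccc1 | intermediate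
11 | dilithio derivative of 5 (lithium alkoxide, 2-lithio-1,3-dithiane; R) | [Li+].[O-][C@H](c1ccc(OCc2ccccc2)c(OCc2ccccc2)c1)C1([Li])SCCCS1 | intermediate
12 | lithium (R)-[3,4-bis(benzyloxy)phenyl]{2-[2,4-bis(benzyloxy)-6-fluorobenzyl]-1,3-dithian-2-yl}methanolate | [Li+].[O-][C@H](c1ccc(OCc2ccccc2)c(OCc2ccccc2)c1)C1(Cc2c(F)cc(OCc3ccccc3)cc2OCc2ccccc2)SCCCS1 | intermediate
13 | (2R)-5,7-bis(benzyloxy)-2-[3,4-bis(benzyloxy)phenyl]spiro[chromane-3,2'-[1,3]dithiane] | c1ccccc1COc1cc(OCc2ccccc2)c2c(c1)O[C@H](c1ccc(OCc3ccccc3)c(OCc3ccccc3)c1)C1(SCCCS1)C2 | intermediate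
14 | (2R)-5,7-bis(benzyloxy)-2-[3,4-bis(benzyloxy)phenyl]chroman-3-one | c1ccccc1COc1cc(OCc2ccccc2)c2c(c1)O[C@H](c1ccc(OCc3ccccc3)c(OCc3ccccc3)c1)C(=O)C2 | intermediate
15 | (2R,3R)-5,7-bis(benzyloxy)-2-[3,4-bis(benzyloxy)phenyl]chroman-3-ol (5,7,3',4'-tetra-O-benzyl-(−)-epicatechin) | c1ccccc1COc1cc(OCc2ccccc2)c2c(c1)O[C@H](c1ccc(OCc3ccccc3)c(OCc3ccccc3)c1)[C@H](O)C2 | intermediate
16 | 4β-(2-ethoxyethoxy)-5,7,3',4'-tetra-O-benzyl-(−)-epicatechin (2,3-cis, 3,4-trans) | c1ccccc1COc1cc(OCc2ccccc2)c2c(c1)O[C@H](c1ccc(OCc3ccccc3)c(OCc3ccccc3)c1)[C@H](O)[C@H]2OCCOCC | intermediate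
17 | octa-O-benzyl epicatechin-(4β→8)-epicatechin | c1ccccc1COc1cc(OCc2ccccc2)c2c(c1)O[C@H](c1ccc(OCc3ccccc3)c(OCc3ccccc3)c1)[C@H](O)[C@H]2c1c(OCc3ccccc3)cc(OCc3ccccc3)c2c1O[C@H](c1ccc(OCc3ccccc3)c(OCc3ccccc3)c1)[C@H](O)C2 | intermediate
18 | dodeca-O-benzyl epicatechin-(4β→8)-epicatechin-(4β→8)-epicatechin | c1ccccc1COc1cc(OCc2ccccc2)c2c(c1)O[C@H](c1ccc(OCc3ccccc3)c(OCc3ccccc3)c1)[C@H](O)[C@H]2c1c(OCc3ccccc3)cc(OCc3ccccc3)c2c1O[C@H](c1ccc(OCc3ccccc3)c(OCc3ccccc3)c1)[C@H](O)[C@H]2c1c(OCc3ccccc3)cc(OCc3ccccc3)c2c1O[C@H](c1ccc(OCc3ccccc3)c(OCc3ccccc3)c1)[C@H](O)C2 | intermediate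
19 | hexadeca-O-benzyl epicatechin-(4β→8)-epicatechin-(4β→8)-epicatechin-(4β→8)-epicatechin | c1ccccc1COc1cc(OCc2ccccc2)c2c(c1)O[C@H](c1ccc(OCc3ccccc3)c(OCc3ccccc3)c1)[C@H](O)[C@H]2c1c(OCc3ccccc3)cc(OCc3ccccc3)c2c1O[C@H](c1ccc(OCc3ccccc3)c(OCc3ccccc3)c1)[C@H](O)[C@H]2c1c(OCc3ccccc3)cc(OCc3ccccc3)c2c1O[C@H](c1ccc(OCc3ccccc3)c(OCc3ccccc3)c1)[C@H](O)[C@H]2c1c(OCc3ccccc3)cc(OCc3ccccc3)c2c1O[C@H](c1ccc(OCc3ccccc3)c(OCc3ccccc3)c1)[C@H](O)C2 | intermediate
20 | epicatechin-(4β→8)-epicatechin-(4β→8)-epicatechin-(4β→8)-epicatechin (the target tetramer; every unit 2R,3R, every interflavan bond 4β) | Oc1cc(O)c2c(c1)O[C@H](c1ccc(O)c(O)c1)[C@H](O)[C@H]2c1c(O)cc(O)c2c1O[C@H](c1ccc(O)c(O)c1)[C@H](O)[C@H]2c1c(O)cc(O)c2c1O[C@H](c1ccc(O)c(O)c1)[C@H](O)[C@H]2c1c(O)cc(O)c2c1O[C@H](c1ccc(O)c(O)c1)[C@H](O)C2 | target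

Total step count: 14. Longest linear sequence: 12 steps (steps 3 to 14, from 6).

Steps most likely to fail

1. Step 7. The alkoxide may add too slowly to the fluoroarene, so that O-benzylation by residual chloride or retro-addition of the dithiane carbinol competes with ring closure. Fallback: set out from 5 and 10, stop after the C-benzylation at 0 °C and isolate (R)-[3,4-bis(benzyloxy)phenyl]{2-[2,4-bis(benzyloxy)-6-fluorobenzyl]-1,3-dithian-2-yl}methanol F1. Treating it with lithium 2,2,6,6-tetramethylpiperidide (3 equiv, THF, −78 → 0 °C) should form the alkoxide, lithiate C8 between fluorine and the C7 ether and, by loss of LiF, give the aryne alkoxide F2 (triple bond C8–C8a). The tethered alkoxide should then add to C8a, the aryne carbon remote from the C7 oxygen and the only one it can reach, and protonation at C8 brings the route back at 13.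

2. Step 2. Coordination of the two thioether sulfurs to ruthenium may stall hydride transfer, and the two bulky ketone substituents may be told apart poorly, which would erode the enantiomeric purity. Fallback: set out from 4; reduction with NaBH4 gives racemic [3,4-bis(benzyloxy)phenyl](1,3-dithian-2-yl)methanol F3. Esterification with (S)-2-methoxy-2-phenylacetic acid (DCC, DMAP) and chromatographic separation of the diastereomers gives the (S)-2-methoxy-2-phenylacetate of the R carbinol F4, and methanolysis (K2CO3, MeOH) brings the route back at 5.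

3. Step 13. The activated monomer may add to the product or to itself, so that the chain grows past the tetramer, and the Lewis acid may cleave and re-form interflavan bonds of the large nucleophile. Fallback: set out from 15; bromination with N-bromosuccinimide (CH2Cl2, −20 °C) blocks C8 and gives 8-bromo-5,7,3',4'-tetra-O-benzylepicatechin F5, and DDQ with 2-ethoxyethanol, as in step 10, gives 8-bromo-4β-(2-ethoxyethoxy)-5,7,3',4'-tetra-O-benzylepicatechin F6. An equimolar TMSOTf coupling with 18 gives the 8-bromo hexadeca-O-benzyl tetramer F7, whose top unit can no longer act as a nucleophile. Hydrogenolysis over Pd(OH)2/C in the presence of Et3N removes the benzyl groups and the bromine together and brings the route back at 20.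

Further compounds
F1 | step 7 | (R)-[3,4-bis(benzyloxy)phenyl]{2-[2,4-bis(benzyloxy)-6-fluorobenzyl]-1,3-dithian-2-yl}methanol | O[C@H](c1ccc(OCc2ccccc2)c(OCc2ccccc2)c1)C1(Cc2c(F)cc(OCc3ccccc3)cc2OCc2ccccc2)SCCCS1
F2 | step 7 | lithium alkoxide of the aryne formed from F1 by loss of LiF (triple bond C8–C8a) | [Li+].[O-][C@H](c1ccc(OCc2ccccc2)c(OCc2ccccc2)c1)C1(CC2=C(OCc3ccccc3)C=C(OCc3ccccc3)C#C2)SCCCS1
F3 | step 2 | racemic [3,4-bis(benzyloxy)phenyl](1,3-dithian-2-yl)methanol | OC(c1ccc(OCc2ccccc2)c(OCc2ccccc2)c1)C1SCCCS1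
F4 | step 2 | (R)-[3,4-bis(benzyloxy)phenyl](1,3-dithian-2-yl)methyl (S)-2-methoxy-2-phenylacetate | CO[C@@H](c1ccccc1)C(=O)O[C@H](c1ccc(OCc2ccccc2)c(OCc2ccccc2)c1)C1SCCCS1
F5 | step 13 | 8-bromo-5,7,3',4'-tetra-O-benzylepicatechin (2R,3R) | c1ccccc1COc1cc(OCc2ccccc2)c2c(c1Br)O[C@H](c1ccc(OCc3ccccc3)c(OCc3ccccc3)c1)[C@H](O)C2
F6 | step 13 | 8-bromo-4β-(2-ethoxyethoxy)-5,7,3',4'-tetra-O-benzylepicatechin | c1ccccc1COc1cc(OCc2ccccc2)c2c(c1Br)O[C@H](c1ccc(OCc3ccccc3)c(OCc3ccccc3)c1)[C@H](O)[C@H]2OCCOCC
F7 | step 13 | 8-bromo hexadeca-O-benzyl epicatechin-(4β→8)-epicatechin-(4β→8)-epicatechin-(4β→8)-epicatechin (bromine at C8 of the uppermost unit) | c1ccccc1COc1cc(OCc2ccccc2)c2c(c1Br)O[C@H](c1ccc(OCc3ccccc3)c(OCc3ccccc3)c1)[C@H](O)[C@H]2c1c(OCc3ccccc3)cc(OCc3ccccc3)c2c1O[C@H](c1ccc(OCc3ccccc3)c(OCc3ccccc3)c1)[C@H](O)[C@H]2c1c(OCc3ccccc3)cc(OCc3ccccc3)c2c1O[C@H](c1ccc(OCc3ccccc3)c(OCc3ccccc3)c1)[C@H](O)[C@H]2c1c(OCc3ccccc3)cc(OCc3ccccc3)c2c1O[C@H](c1ccc(OCc3ccccc3)c(OCc3ccccc3)c1)[C@H](O)C2
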